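Everything rests on cutting two bonds of the three-carbon tether: C-alpha–C-beta beside ring carbon C1, and the acyl C–O bond of the stearate. The feature exploited is that benzylic C-alpha on C1 of the benzene ring can stem from the formyl carbon of 5-hydroxyvanillin, while C-beta, C-gamma and the ester oxygen map onto oxirane. In one flask a lithiated dithiane opens the epoxide and the primary alkoxide released is captured by stearoyl chloride, which completes the skeleton. The precursor is the 1,3-dithiane of the aldehyde with the phenols on C3 and C4 masked as benzyl ethers. Desulfurisation and hydrogenolysis then unveil the target.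

Key step: step 3

Remark: the target has no stereocentre and no configured double bond, so no step has to set or preserve stereochemistry. Ethylene oxide is taken as its commercial THF solution.

Step 1
Reactants: 1 3,4-dihydroxy-5-methoxybenzaldehyde (5-hydroxyvanillin); 2 benzyl bromide
Product: 3 3,4-bis(benzyloxy)-5-methoxybenzaldehyde
Conditions: BnBr (2.3 equiv), K2CO3 (3 equiv), DMF, N2, rt → 60 °C
Reagents that add atoms: benzyl bromide 2, BrCc1ccccc1
Why: Williamson ether synthesis, in which the two phenoxides made by K2CO3 displace bromide from 2 by SN2 under nitrogen (the catecholate is air-sensitive), and benzyl is the mask of choice because it carries no proton that rivals the dithiane C2–H and no electrophilic silicon or acyl centre that the later alkoxide could attack.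

Step 2
Reactants: 3 3,4-bis(benzyloxy)-5-methoxybenzaldehyde; 4 propane-1,3-dithiol
Product: 5 2-[3,4-bis(benzyloxy)-5-methoxyphenyl]-1,3-dithiane
Conditions: HS(CH2)3SH (1.1 equiv), BF3·OEt2 (0.2 equiv), CH2Cl2, 0 °C → rt
Reagents that add atoms: propane-1,3-dithiol 4, SCCCS
Why: Lewis acid catalysed thioacetalisation of an aromatic aldehyde, driven by loss of water, in which a substoichiometric charge of BF3·OEt2 and barely more than one equivalent of dithiol at low temperature leave the aryl benzyl ethers untouched, since their cleavage by thiol and Lewis acid needs a large excess of both.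

Step 3
Reactants: 5 2-[3,4-bis(benzyloxy)-5-methoxyphenyl]-1,3-dithiane; 6 ethylene oxide (oxirane); 7 stearoyl chloride (octadecanoyl chloride)
Product: 10 2-{2-[3,4-bis(benzyloxy)-5-methoxyphenyl]-1,3-dithian-2-yl}ethyl stearate, via lithiodithiane 8 (not isolated), via lithium alkoxide 9 (not isolated)
Conditions: n-BuLi (1.05 equiv), THF, −78 → −20 °C; 6 (THF solution, 1.5 equiv), −78 → 0 °C; Ar purge; 7 (1.2 equiv, in THF), 0 °C → rt
Reagents that add atoms: ethylene oxide 6, C1CO1; stearoyl chloride 7, CCCCCCCCCCCCCCCCCC(=O)Cl; n-butyllithium, [Li]CCCC (its lithium stays only in 8 and 9, not in 10)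
Why: n-BuLi removes the C2–H of 5, which as a benzylic C–H between two sulfur atoms is far more acidic than the OCH2Ph or ring protons, and the soft carbanion 8 attacks a CH2 of the strained epoxide in an SN2 ring opening that forms the C-alpha–C-beta bond and releases the oxygen as the primary lithium alkoxide 9. Addition–elimination of 9 on the acid chloride 7 then forms the ester C–O bond in the same flask with loss of LiCl. The closest known reaction type is the Corey–Seebach alkylation of 2-aryl-2-lithio-1,3-dithianes with epoxides followed by in situ O-acylation of the alkoxide. No ring is closed and no stereocentre is created, and the symmetric epoxide raises no question of regiochemistry. The step needs chemoselective acylation at the C-gamma oxygen only, which the substrate secures because both phenol oxygens are benzyl ethers and 9 is the sole oxygen nucleophile present. A small excess of epoxide uses up all of 8 so that no C-acylation can occur, and the volatile remainder is swept out with argon before 7 is added at 0 °C, where the acid chloride stays in solution.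

Step 4
Reactants: 10 2-{2-[3,4-bis(benzyloxy)-5-methoxyphenyl]-1,3-dithian-2-yl}ethyl stearate
Product: 11 3-[3,4-bis(benzyloxy)-5-methoxyphenyl]propyl stearate
Conditions: Raney Ni (W-2, freshly prepared, washed to neutrality, excess), THF/EtOH, rt → 50 °C; filtration through Celite, short silica column
Reagents that add atoms: none
Why: Raney nickel hydrogenolysis of a dithioketal (second stage of a Mozingo reduction) replaces both benzylic C–S bonds by C–H with the hydrogen stored in the fresh catalyst, the neutral-washed metal leaves the aliphatic ester, the methyl ether and the arene alone, and any benzyl ether that falls off early does no harm because such material converges on 12 in step 5.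

Step 5
Reactants: 11 3-[3,4-bis(benzyloxy)-5-methoxyphenyl]propyl stearate
Product: 12 3-(3,4-dihydroxy-5-methoxyphenyl)propyl stearate (target)
Conditions: H2 (1 atm), 10% Pd/C, EtOAc/EtOH, rt; filtration through Celite under Ar
Reagents that add atoms: none
Why: Catalytic hydrogenolysis of the two aryl benzyl ethers over Pd/C, which should run cleanly because all sulfur left with the nickel in step 4, and which spares the aryl methyl ether and the ester, whose alkyl C–O bond lies three carbons from the ring and is neither benzylic nor allylic.

Compound list
1 | 3,4-dihydroxy-5-methoxybenzaldehyde (5-hydroxyvanillin) | COc1cc(C=O)cc(O)c1O | starting material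
2 | benzyl bromide | BrCc1ccccc1 | starting material
3 | 3,4-bis(benzyloxy)-5-methoxybenzaldehyde | COc1cc(C=O)cc(OCc2ccccc2)c1OCc1ccccc1 | intermediate
4 | propane-1,3-dithiol | SCCCS | starting material
5 | 2-[3,4-bis(benzyloxy)-5-methoxyphenyl]-1,3-dithiane | COc1cc(C2SCCCS2)cc(OCc2ccccc2)c1OCc1ccccc1 | intermediate
6 | ethylene oxide (oxirane) | C1CO1 | starting material
7 | stearoyl chloride (octadecanoyl chloride) | CCCCCCCCCCCCCCCCCC(=O)Cl | starting material
8 | 2-lithio-2-[3,4-bis(benzyloxy)-5-methoxyphenyl]-1,3-dithiane | [Li]C1(SCCCS1)c1cc(OC)c(OCc2ccccc2)c(OCc2ccccc2)c1 | intermediate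
9 | lithium 2-{2-[3,4-bis(benzyloxy)-5-methoxyphenyl]-1,3-dithian-2-yl}ethanolate | [Li]OCCC1(SCCCS1)c1cc(OC)c(OCc2ccccc2)c(OCc2ccccc2)c1 | intermediate
10 | 2-{2-[3,4-bis(benzyloxy)-5-methoxyphenyl]-1,3-dithian-2-yl}ethyl stearate | CCCCCCCCCCCCCCCCCC(=O)OCCC1(SCCCS1)c1cc(OC)c(OCc2ccccc2)c(OCc2ccccc2)c1 | intermediate
11 | 3-[3,4-bis(benzyloxy)-5-methoxyphenyl]propyl stearate | CCCCCCCCCCCCCCCCCC(=O)OCCCc1cc(OC)c(OCc2ccccc2)c(OCc2ccccc2)c1 | intermediate
12 | 3-(3,4-dihydroxy-5-methoxyphenyl)propyl stearate | CCCCCCCCCCCCCCCCCC(=O)OCCCc1cc(O)c(O)c(OC)c1 | target

Total step count: 5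
Longest linear sequence: 5 steps (1 → 3 → 5 → 10 → 11 → 12)

Steps most likely to fail

Step 3. The stabilised and hindered tertiary carbanion may open the epoxide too slowly. Leftover carbanion and leftover epoxide would then compete for the acid chloride, and the one-flask acylation would turn messy. The fallback sets out from 8 (made from 5 with n-BuLi as in step 3). It swaps the epoxide for a far stronger two-carbon electrophile and uncouples the esterification. 1,3,2-Dioxathiolane 2,2-dioxide (ethylene sulfate, O=S1(=O)OCCO1) in THF at −78 → 0 °C should be opened at carbon to give lithium 2-{2-[3,4-bis(benzyloxy)-5-methoxyphenyl]-1,3-dithian-2-yl}ethyl sulfate F1. Catalytic H2SO4 and a little water in THF at rt should hydrolyse the sulfate monoester to 2-{2-[3,4-bis(benzyloxy)-5-methoxyphenyl]-1,3-dithian-2-yl}ethanol F2. This alcohol is purified and then acylated with 7, Et3N and catalytic DMAP in CH2Cl2, which comes back to the route at 10.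

Step 4. Three things may go wrong:
- Material may be held back on the large nickel surface.
- Residual alkali in the catalyst may attack the ester.
- A hydrogen-poor catalyst batch may cause elimination to a cinnamyl-type olefin, whose allylic ester would then be lost by hydrogenolysis in step 5.

The fallback sets out from 10 and avoids nickel altogether, replacing reductive C–S cleavage by unmasking and deoxygenation. Alkylative hydrolysis of the dithiane (MeI, CaCO3, MeCN/H2O, 40 °C) should give the aryl ketone 3-[3,4-bis(benzyloxy)-5-methoxyphenyl]-3-oxopropyl stearate F3. Ionic hydrogenation of this electron-rich aryl ketone (Et3SiH, CF3CO2H, CH2Cl2, 0 °C → rt) should then take the carbonyl down to CH2, which comes back to the route at 11. Both operations are run without soluble base, because a β-acyloxy ketone would shed stearate by E1cB elimination.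

Step 5. Traces of sulfur carried over may poison the palladium surface and stall the hydrogenolysis. Long handling may also expose the liberated catechol to air oxidation. The fallback sets out from 11 and exchanges hydrogenolysis for Lewis acid debenzylation. It uses BCl3 with pentamethylbenzene as a benzyl cation scavenger that is not Lewis basic, in CH2Cl2 at −78 °C, with a cold MeOH quench. This is indifferent to sulfur and, at that temperature, should spare the ester and the aryl methyl ether. It comes back to the route at 12, and no new compound arises on this way (F0).

Further compounds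
F1 | step 3 | lithium 2-{2-[3,4-bis(benzyloxy)-5-methoxyphenyl]-1,3-dithian-2-yl}ethyl sulfate | [Li+].[O-]S(=O)(=O)OCCC1(SCCCS1)c1cc(OC)c(OCc2ccccc2)c(OCc2ccccc2)c1
F2 | step 3 | 2-{2-[3,4-bis(benzyloxy)-5-methoxyphenyl]-1,3-dithian-2-yl}ethanol | OCCC1(SCCCS1)c1cc(OC)c(OCc2ccccc2)c(OCc2ccccc2)c1
F3 | step 4 | 3-[3,4-bis(benzyloxy)-5-methoxyphenyl]-3-oxopropyl stearate | CCCCCCCCCCCCCCCCCC(=O)OCCC(=O)c1cc(OC)c(OCc2ccccc2)c(OCc2ccccc2)c1
F0 | step 5 | none | none
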